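**Plan**

- Numbering is prostanoid: C1 is the ester carbon, the ring is C8–C12, the octenyl chain is C13–C20. Retrosynthetic cuts, in order: C12–OAc; C10–Cl (through the 10,11-epoxide); C7=C8 (through a C8 selenide); then the ring bond C8–C12 together with C12–O, which unravels the cyclopentenone to a furan; then C5=C6, C7–C8 and C13–furan of the open-chain furylcarbinol.
- Enabling feature: the cyclopent-2-enone C9(=O)–C10=C11, whose quaternary C12 carries oxygen and the octenyl chain and sits next to chain-bearing C8, is a 4-oxygenated 4,5-disubstituted cyclopentenone. That is the product pattern of a Piancatelli rearrangement of a 2,5-disubstituted furan-2-yl carbinol (carbinol carbon = C8, furan carbons = C9–C12).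
- Forward order: the octenyl chain is put on the furan, the upper chain is grown from the furfural carbon (acetate aldol, reduction, Wittig), the only ring closes in the rearrangement, and C7=C8, C10–Cl and the acetate follow on the finished skeleton.
- Stereochemistry: 14Z is bought with (Z)-oct-2-en-1-ol; 5Z comes from the salt-free Wittig reaction; 12R from the chiral acid that steers the conrotatory closure; 7E from the selenoxide elimination. The carbinol centre and C8 are transient and need no control.

Key step: step 8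

Assumption: the hand of the chiral acid that leads to 12R cannot be derived from precedent; the (R)-acid is written, and its mirror image is to be used if a first run shows the opposite sense.

**Route**

Step 1
Reactants: 1 (Z)-oct-2-en-1-ol
Product: 2 (Z)-1-bromooct-2-ene
Conditions: CBr4, PPh3, CH2Cl2, 0 °C
Reagents that add atoms: tetrabromomethane, BrC(Br)(Br)Br
Why: Appel bromination converts the primary allylic alcohol under neutral conditions at 0 °C, so the Z olefin should be retained and no allylic transposition is expected.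

Step 2
Reactants: 3 2-(diethoxymethyl)furan; 2 (Z)-1-bromooct-2-ene
Product: 6 5-[(2Z)-oct-2-en-1-yl]furan-2-carbaldehyde, via lithiated furan acetal 4 (not isolated), via alkylated furan acetal 5 (not isolated)
Conditions: n-BuLi, THF, −78 → −20 °C; 2, −78 °C → rt; then 1 M HCl, THF, rt
Reagents that add atoms: water, O
Why: α-Lithiation of the furan acetal at C5, SN2 alkylation of the furyllithium at the primary allylic carbon and acetal hydrolysis are standard furan chemistry, and lithiating before the allyl group is present avoids deprotonation of a furyl-allyl methylene.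

Step 3
Reactants: 6 5-[(2Z)-oct-2-en-1-yl]furan-2-carbaldehyde; 7 methyl acetate
Product: 9 methyl 3-hydroxy-3-{5-[(2Z)-oct-2-en-1-yl]furan-2-yl}propanoate (racemic), via lithium ester enolate 8 (not isolated)
Conditions: LiN(iPr)2, THF, −78 °C; then 6, −78 °C; aq. NH4Cl
Reagents that add atoms: none
Why: Lithium enolate aldol addition of methyl acetate to the non-enolisable furfural forms the C7–C8 bond, and the carbinol carbon is made racemic on purpose because its configuration is erased in step 8.

Step 4
Reactants: 9 methyl 3-hydroxy-3-{5-[(2Z)-oct-2-en-1-yl]furan-2-yl}propanoate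
Product: 10 methyl 3-[(tert-butyldimethylsilyl)oxy]-3-{5-[(2Z)-oct-2-en-1-yl]furan-2-yl}propanoate (racemic)
Conditions: TBSCl, imidazole, DMF, rt
Reagents that add atoms: tert-butyldimethylsilyl chloride, CC(C)(C)[Si](C)(C)Cl
Why: Standard silyl protection of the secondary furylcarbinol masks it for the ester reduction and the basic ylide that follow.

Step 5
Reactants: 10 methyl 3-[(tert-butyldimethylsilyl)oxy]-3-{5-[(2Z)-oct-2-en-1-yl]furan-2-yl}propanoate
Product: 11 3-[(tert-butyldimethylsilyl)oxy]-3-{5-[(2Z)-oct-2-en-1-yl]furan-2-yl}propanal (racemic)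
Conditions: iBu2AlH, CH2Cl2, −78 °C; aq. potassium sodium tartrate
Reagents that add atoms: none
Why: Partial reduction of a β-silyloxy methyl ester with iBu2AlH at −78 °C should stop at the aldehyde because the tetrahedral aluminium hemiacetal persists until work-up.

Step 6
Reactants: 11 3-[(tert-butyldimethylsilyl)oxy]-3-{5-[(2Z)-oct-2-en-1-yl]furan-2-yl}propanal; 12 (4-carboxybutyl)triphenylphosphonium bromide
Product: 15 methyl (5Z)-8-[(tert-butyldimethylsilyl)oxy]-8-{5-[(2Z)-oct-2-en-1-yl]furan-2-yl}oct-5-enoate (racemic), via phosphorus ylide 13 (not isolated), via sodium carboxylate 14 (not isolated)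
Conditions: NaN(SiMe3)2, THF, 0 °C; 11, −78 °C → rt; then MeI, DMF, rt
Reagents that add atoms: iodomethane, CI
Why: Salt-free Wittig olefination with the non-stabilised carboxylate ylide should give the cis C5=C6 olefin through the kinetically favoured cis-oxaphosphetane, and the sodium carboxylate is O-methylated in the same flask.

Step 7
Reactants: 15 methyl (5Z)-8-[(tert-butyldimethylsilyl)oxy]-8-{5-[(2Z)-oct-2-en-1-yl]furan-2-yl}oct-5-enoate
Product: 16 methyl (5Z)-8-hydroxy-8-{5-[(2Z)-oct-2-en-1-yl]furan-2-yl}oct-5-enoate (racemic)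
Conditions: Bu4NF, THF, 0 °C
Reagents that add atoms: none
Why: Fluoride-mediated desilylation should free the furylcarbinol without touching the methyl ester or either Z olefin.

Step 8
Reactants: 16 methyl (5Z)-8-hydroxy-8-{5-[(2Z)-oct-2-en-1-yl]furan-2-yl}oct-5-enoate
Product: 17 methyl (5Z)-7-{(1S,2R)-2-hydroxy-2-[(2Z)-oct-2-en-1-yl]-5-oxocyclopent-3-en-1-yl}hept-5-enoate
Conditions: (R)-3,3′-bis(2,4,6-triisopropylphenyl)-BINOL N-triflylphosphoramide (10 mol %), H2O (5 equiv), toluene, 40 °C
Reagents that add atoms: water, O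
Why: Proposed new method: the chiral acid ionises the furylcarbinol to a 5-alkylfurfuryl cation, water adds at the octenyl-bearing furan carbon (the future C12), the resulting 2-hydroxy-2,5-dihydrofuran opens to a 9,12-dihydroxypentadienyl cation spanning C8–C12, and this forms the C8–C12 bond and tautomerises to the enone. The closest known reactions are the racemic oxa-Piancatelli rearrangement of 5-alkyl-2-furylcarbinols under Dy(OTf)3 or ZnCl2 catalysis and the chiral phosphoric acid-catalysed aza-Piancatelli rearrangement with anilines, so what is untested is chiral-anion control when water is the terminating nucleophile. The cyclopentenone ring closes by thermal conrotatory 4π electrocyclisation of the pentadienyl cation (Nazarov-type), not by a polar aldol-type closure. C12 is fixed by the direction of conrotation, which the phosphoramide anion should impose by hydrogen bonding to both hydroxyl groups of the cation within a tight ion pair, and C8 should follow as trans to the C12 hydroxyl, the relative outcome of conrotation known for 5-substituted furylcarbinols. The step needs water to enter at C12 and the closure to outrun loss of a C7 proton to a conjugated furyl diene: the 2,5-disubstituted furan has no other productive site (attack at the carbinol carbon merely returns 16), the 5-alkyl group stabilises the cation so that mild temperature suffices, and the non-polar medium keeps the ion pair intact.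

Step 9
Reactants: 17 methyl (5Z)-7-{(1S,2R)-2-hydroxy-2-[(2Z)-oct-2-en-1-yl]-5-oxocyclopent-3-en-1-yl}hept-5-enoate
Product: 19 methyl (5Z)-7-{(2R)-2-[(2Z)-oct-2-en-1-yl]-5-oxo-1-(phenylselanyl)-2-[(triethylsilyl)oxy]cyclopent-3-en-1-yl}hept-5-enoate, via bis-silyl dienol ether 18 (not isolated)
Conditions: Et3SiOTf (2.2 equiv), Et3N, CH2Cl2, −78 → 0 °C; then PhSeCl (1.05 equiv), −78 °C
Reagents that add atoms: triethylsilyl trifluoromethanesulfonate, CC[Si](CC)(CC)OS(=O)(=O)C(F)(F)F; benzeneselenenyl chloride, Cl[Se]c1ccccc1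
Why: Soft enolisation with a silyl triflate and Et3N silylates the C12 hydroxyl and turns the ketone, whose only α-hydrogen is at C8, into its dienol silyl ether without enolising the ester, and α-selenenylation of that silyl enol ether then places selenium at C8, a centre whose configuration is lost in step 10 and needs no control.

Step 10
Reactants: 19 methyl (5Z)-7-{(2R)-2-[(2Z)-oct-2-en-1-yl]-5-oxo-1-(phenylselanyl)-2-[(triethylsilyl)oxy]cyclopent-3-en-1-yl}hept-5-enoate
Product: 21 methyl (5Z,7E,12R,14Z)-9-oxo-12-[(triethylsilyl)oxy]prosta-5,7,10,14-tetraenoate, via selenoxide 20 (not isolated)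
Conditions: 30% H2O2, pyridine, CH2Cl2, 0 °C → rt
Reagents that add atoms: none
Why: Selenide oxidation and selenoxide syn-elimination, which can only take a hydrogen from C7 because C12 is quaternary, should give the exocyclic olefin, expected mainly as the 7E isomer in which C6 lies away from the C9 oxygen as in aldol-derived alkylidenecyclopentenones.

Step 11
Reactants: 21 methyl (5Z,7E,12R,14Z)-9-oxo-12-[(triethylsilyl)oxy]prosta-5,7,10,14-tetraenoate
Product: 22 methyl (5Z,7E,14Z)-10,11-epoxy-9-oxo-12-[(triethylsilyl)oxy]prosta-5,7,14-trienoate (C12 arranged as in 21; epoxide face not defined)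
Conditions: 30% H2O2, NaOH (0.2 equiv), MeOH, 0 °C
Reagents that add atoms: hydrogen peroxide, OO
Why: Weitz–Scheffer nucleophilic epoxidation leaves the isolated 14Z olefin untouched and should select the ring enone, because nucleophiles add at C11 of cross-conjugated cyclopentenone prostanoids and only C10 offers an unsubstituted α-carbon for fast oxirane closure, while the epoxide configuration is irrelevant since both new centres vanish in step 12.

Step 12
Reactants: 22 methyl (5Z,7E,14Z)-10,11-epoxy-9-oxo-12-[(triethylsilyl)oxy]prosta-5,7,14-trienoate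
Product: 24 methyl (5Z,7E,12R,14Z)-10-chloro-12-hydroxy-9-oxoprosta-5,7,10,14-tetraenoate, via chlorohydrin 23 (not isolated)
Conditions: conc. HCl, THF, 0 °C → rt
Reagents that add atoms: hydrogen chloride, Cl
Why: Chloride opens the α,β-epoxy ketone at the carbonyl-activated C10 (C11 is neopentylic), the β-hydroxy-α-chloro ketone dehydrates through its enol to the 2-chloroenone (the known epoxy ketone to α-chloroenone conversion), and the same aqueous acid cleaves the triethylsilyl ether while the C12 carbinol, flanked by two electron-poor olefins, should resist ionisation.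

Step 13
Reactants: 24 methyl (5Z,7E,12R,14Z)-10-chloro-12-hydroxy-9-oxoprosta-5,7,10,14-tetraenoate
Product: 25 methyl (5Z,7E,12R,14Z)-12-acetoxy-10-chloro-9-oxoprosta-5,7,10,14-tetraenoate
Conditions: Ac2O, DMAP, pyridine, CH2Cl2, 0 °C → rt
Reagents that add atoms: acetic anhydride, CC(=O)OC(C)=O
Why: DMAP-catalysed acylation of the tertiary C12 alcohol should proceed cleanly because no enolisable hydrogen or ionisable carbinol remains, and it leaves C12 and the olefin geometries untouched.

**Compound list**

1 | (Z)-oct-2-en-1-ol | CCCCC/C=C\CO | starting material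
2 | (Z)-1-bromooct-2-ene | CCCCC/C=C\CBr | intermediate
3 | 2-(diethoxymethyl)furan | CCOC(OCC)c1ccco1 | starting material
4 | [5-(diethoxymethyl)furan-2-yl]lithium | CCOC(OCC)c1ccc([Li])o1 | intermediate (not isolated)
5 | 2-(diethoxymethyl)-5-[(2Z)-oct-2-en-1-yl]furan | CCCCC/C=C\Cc1ccc(o1)C(OCC)OCC | intermediate (not isolated)
6 | 5-[(2Z)-oct-2-en-1-yl]furan-2-carbaldehyde | CCCCC/C=C\Cc1ccc(C=O)o1 | intermediate
7 | methyl acetate | COC(C)=O | starting material
8 | lithium 1-methoxyethen-1-olate | [Li]OC(=C)OC | intermediate (not isolated)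
9 | methyl 3-hydroxy-3-{5-[(2Z)-oct-2-en-1-yl]furan-2-yl}propanoate, racemic | CCCCC/C=C\Cc1ccc(o1)C(O)CC(=O)OC | intermediate
10 | methyl 3-[(tert-butyldimethylsilyl)oxy]-3-{5-[(2Z)-oct-2-en-1-yl]furan-2-yl}propanoate, racemic | CCCCC/C=C\Cc1ccc(o1)C(O[Si](C)(C)C(C)(C)C)CC(=O)OC | intermediate
11 | 3-[(tert-butyldimethylsilyl)oxy]-3-{5-[(2Z)-oct-2-en-1-yl]furan-2-yl}propanal, racemic | CCCCC/C=C\Cc1ccc(o1)C(O[Si](C)(C)C(C)(C)C)CC=O | intermediate
12 | (4-carboxybutyl)triphenylphosphonium bromide | OC(=O)CCCC[P+](c1ccccc1)(c1ccccc1)c1ccccc1.[Br-] | starting material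
13 | sodium 5-(triphenylphosphoranylidene)pentanoate | [Na+].[O-]C(=O)CCCC=P(c1ccccc1)(c1ccccc1)c1ccccc1 | intermediate (not isolated)
14 | sodium (5Z)-8-[(tert-butyldimethylsilyl)oxy]-8-{5-[(2Z)-oct-2-en-1-yl]furan-2-yl}oct-5-enoate, racemic | CCCCC/C=C\Cc1ccc(o1)C(O[Si](C)(C)C(C)(C)C)C/C=C\CCCC(=O)[O-].[Na+] | intermediate (not isolated)
15 | methyl (5Z)-8-[(tert-butyldimethylsilyl)oxy]-8-{5-[(2Z)-oct-2-en-1-yl]furan-2-yl}oct-5-enoate, racemic | CCCCC/C=C\Cc1ccc(o1)C(O[Si](C)(C)C(C)(C)C)C/C=C\CCCC(=O)OC | intermediate
16 | methyl (5Z)-8-hydroxy-8-{5-[(2Z)-oct-2-en-1-yl]furan-2-yl}oct-5-enoate, racemic | CCCCC/C=C\Cc1ccc(o1)C(O)C/C=C\CCCC(=O)OC | intermediate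
17 | methyl (5Z)-7-{(1S,2R)-2-hydroxy-2-[(2Z)-oct-2-en-1-yl]-5-oxocyclopent-3-en-1-yl}hept-5-enoate (8S,12R in prostanoid numbering; C8 chain trans to the C12 hydroxyl) | CCCCC/C=C\C[C@@]1(O)C=CC(=O)[C@H]1C/C=C\CCCC(=O)OC | intermediate
18 | methyl (5Z)-7-{(5R)-5-[(2Z)-oct-2-en-1-yl]-2,5-bis[(triethylsilyl)oxy]cyclopenta-1,3-dien-1-yl}hept-5-enoate | CCCCC/C=C\C[C@@]1(O[Si](CC)(CC)CC)C=CC(O[Si](CC)(CC)CC)=C1C/C=C\CCCC(=O)OC | intermediate (not isolated)
19 | methyl (5Z)-7-{(2R)-2-[(2Z)-oct-2-en-1-yl]-5-oxo-1-(phenylselanyl)-2-[(triethylsilyl)oxy]cyclopent-3-en-1-yl}hept-5-enoate (selenium-bearing C8 not defined) | CCCCC/C=C\C[C@@]1(O[Si](CC)(CC)CC)C=CC(=O)C1([Se]c1ccccc1)C/C=C\CCCC(=O)OC | intermediate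
20 | Se-oxide of 19 | CCCCC/C=C\C[C@@]1(O[Si](CC)(CC)CC)C=CC(=O)C1([Se](=O)c1ccccc1)C/C=C\CCCC(=O)OC | intermediate (not isolated)
21 | methyl (5Z,7E,12R,14Z)-9-oxo-12-[(triethylsilyl)oxy]prosta-5,7,10,14-tetraenoate | CCCCC/C=C\C[C@@]1(O[Si](CC)(CC)CC)C=CC(=O)/C1=C/C=C\CCCC(=O)OC | intermediate
22 | methyl (5Z,7E,14Z)-10,11-epoxy-9-oxo-12-[(triethylsilyl)oxy]prosta-5,7,14-trienoate (C12 arranged as in 21, formally 12S because the epoxide changes the priorities; epoxide face not defined) | CCCCC/C=C\C[C@@]1(O[Si](CC)(CC)CC)C2OC2C(=O)/C1=C/C=C\CCCC(=O)OC | intermediate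
23 | methyl (5Z,7E,14Z)-10-chloro-11,12-dihydroxy-9-oxoprosta-5,7,14-trienoate (C12 arranged as in 21; C10 and C11 not defined) | CCCCC/C=C\C[C@@]1(O)C(O)C(Cl)C(=O)/C1=C/C=C\CCCC(=O)OC | intermediate (not isolated)
24 | methyl (5Z,7E,12R,14Z)-10-chloro-12-hydroxy-9-oxoprosta-5,7,10,14-tetraenoate | CCCCC/C=C\C[C@@]1(O)C=C(Cl)C(=O)/C1=C/C=C\CCCC(=O)OC | intermediate
25 | methyl (5Z,7E,12R,14Z)-12-acetoxy-10-chloro-9-oxoprosta-5,7,10,14-tetraenoate | CCCCC/C=C\C[C@@]1(OC(C)=O)C=C(Cl)C(=O)/C1=C/C=C\CCCC(=O)OC | target

**Count and risks**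

Total: 13 steps. Longest linear sequence: 13 steps (steps 1–13 from 1; 12 steps from 3).

1. Step 8 (labelled). What may go wrong: water loosens the contact between the cation and the chiral anion so that the sense of conrotation is poorly controlled, and slow ionisation of the aliphatic carbinol lets elimination toward C7 compete. Fallback: setting out from 16, the rearrangement is run without chiral control under a known racemic oxa-Piancatelli protocol (Dy(OTf)3, 10 mol %, MeCN–H2O, 80 °C). This should give 17 together with its mirror image, methyl (5Z)-7-{(1R,2S)-2-hydroxy-2-[(2Z)-oct-2-en-1-yl]-5-oxocyclopent-3-en-1-yl}hept-5-enoate F1. The two are separated by preparative HPLC on a polysaccharide-carbamate chiral stationary phase, and the route is rejoined at 17.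

2. Step 9. What may go wrong: carbon–selenium bond formation at the fully substituted C8 beside the quaternary C12 is slow, which leaves PhSeCl free to add across the two Z olefins. Fallback: setting out from 18 (made as in the first half of step 9 and freed from ammonium triflate by a bicarbonate wash), Saegusa–Ito oxidation with Pd(OAc)2 (1.1 equiv, MeCN, rt) replaces selenium. The palladium enolate can only undergo β-hydride elimination toward C7, so it should deliver 21 directly, where the route is rejoined. This detour makes no compound outside the list (F0).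

3. Step 11. What may go wrong: hydroperoxide or hydroxide attacks C7 or C5 of the exocyclic dienone instead of C11, giving the wrong site selectivity and eroding the 5Z/7E geometry by reversible addition. Fallback: setting out from 17, the chlorine is introduced while the ring enone is the only electrophilic olefin. Silylation (Et3SiOTf, 2,6-lutidine, CH2Cl2, −78 °C) should give the C12 triethylsilyl ether of 17 F2. Alkaline H2O2 as in step 11 should give its 10,11-epoxide F3. Conc. HCl in THF should lead, through the 10-chloro-11,12-diol F4, to the 10-chloro analogue of 17 F5 with loss of the silyl group. The conditions of step 9 then lead through the chlorinated bis-silyl dienol ether F6 to the C8 phenylselenide F7, and those of step 10 through the selenoxide F8 to the triethylsilyl ether of 24 F9. HF·pyridine in THF at 0 °C removes the silyl group, and the route is rejoined at 24.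

**Further compounds**

F1 | step 8 | methyl (5Z)-7-{(1R,2S)-2-hydroxy-2-[(2Z)-oct-2-en-1-yl]-5-oxocyclopent-3-en-1-yl}hept-5-enoate (enantiomer of 17) | CCCCC/C=C\C[C@]1(O)C=CC(=O)[C@@H]1C/C=C\CCCC(=O)OC
F0 | step 9 | none | none
F2 | step 11 | methyl (5Z)-7-{(1S,2R)-2-[(2Z)-oct-2-en-1-yl]-5-oxo-2-[(triethylsilyl)oxy]cyclopent-3-en-1-yl}hept-5-enoate (triethylsilyl ether of 17) | CCCCC/C=C\C[C@@]1(O[Si](CC)(CC)CC)C=CC(=O)[C@H]1C/C=C\CCCC(=O)OC
F3 | step 11 | 10,11-epoxide of F2 (C8 and C12 arranged as in 17; epoxide face not defined) | CCCCC/C=C\C[C@@]1(O[Si](CC)(CC)CC)C2OC2C(=O)[C@H]1C/C=C\CCCC(=O)OC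
F4 | step 11 | methyl (5Z,14Z)-10-chloro-11,12-dihydroxy-9-oxoprosta-5,14-dienoate (C8 and C12 arranged as in 17; C10 and C11 not defined) | CCCCC/C=C\C[C@@]1(O)C(O)C(Cl)C(=O)[C@H]1C/C=C\CCCC(=O)OC
F5 | step 11 | methyl (5Z)-7-{4-chloro-2-hydroxy-2-[(2Z)-oct-2-en-1-yl]-5-oxocyclopent-3-en-1-yl}hept-5-enoate (C8 and C12 arranged as in 17) | CCCCC/C=C\C[C@@]1(O)C=C(Cl)C(=O)[C@H]1C/C=C\CCCC(=O)OC
F6 | step 11 | 10-chloro analogue of 18 (bis-triethylsilyl dienol ether of F5) | CCCCC/C=C\C[C@@]1(O[Si](CC)(CC)CC)C=C(Cl)C(O[Si](CC)(CC)CC)=C1C/C=C\CCCC(=O)OC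
F7 | step 11 | 10-chloro analogue of 19 (C8 phenylselenide; C8 not defined) | CCCCC/C=C\C[C@@]1(O[Si](CC)(CC)CC)C=C(Cl)C(=O)C1([Se]c1ccccc1)C/C=C\CCCC(=O)OC
F8 | step 11 | Se-oxide of F7 | CCCCC/C=C\C[C@@]1(O[Si](CC)(CC)CC)C=C(Cl)C(=O)C1([Se](=O)c1ccccc1)C/C=C\CCCC(=O)OC
F9 | step 11 | methyl (5Z,7E,12R,14Z)-10-chloro-9-oxo-12-[(triethylsilyl)oxy]prosta-5,7,10,14-tetraenoate (triethylsilyl ether of 24) | CCCCC/C=C\C[C@@]1(O[Si](CC)(CC)CC)C=C(Cl)C(=O)/C1=C/C=C\CCCC(=O)OC
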